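The synthesis rests on cutting both aryl bonds of C4 after opening the lactone at O1–C2. C4 is a methine bearing ring-A carbon C4a, C1 of a guaiacyl ring and the C3H2–C2(=O) arm, so it is the β-carbon of an acrylate carrying two different aryl groups. One palladium-catalysed, chiral-anion-controlled three-component coupling puts the guaiacyl group (from a diazonium salt) and ring A (from a boronic acid with boron at the future C4a, flanked by the C8a oxygen and the C5 styryl arm) on the terminal carbon of benzyl acrylate and sets C4 (R). The precursors are a perbenzylated (E)-stilbenyl boronic acid, a benzyl-protected guaiacyl diazonium tetrafluoroborate and benzyl acrylate.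

Key step: step 9

Remark on the chemistry: which antipode of the chiral phosphoric acid delivers (R) at C4 with this boronic acid cannot be predicted with certainty. It is assumed to be settled by a pilot run with both antipodes, and the route is written for the one that gives (R).

Step 1
Reactants: 1 3,5-bis(benzyloxy)benzaldehyde
Product: 2 2-bromo-3,5-bis(benzyloxy)benzaldehyde
Conditions: NBS (1.0 equiv), MeCN, 0 °C to rt, dark
Reagents that add atoms: N-bromosuccinimide O=C1CCC(=O)N1Br
Why: Electrophilic aromatic bromination; C2 is activated ortho by one benzyloxy group and para by the other, and one equivalent of NBS should brominate there in preference to the more crowded C4 between the two ether groups, as is usual for 3,5-dialkoxybenzaldehydes.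

Step 2
Reactants: 3 4-(benzyloxy)-3-methoxybenzaldehyde (O-benzylvanillin)
Product: 4 [4-(benzyloxy)-3-methoxyphenyl]methanol
Conditions: NaBH4, MeOH/THF, 0 °C
Reagents that add atoms: none
Why: Borohydride reduction of the aldehyde to the benzylic alcohol; the benzyl and methyl ethers are inert to hydride.

Step 3
Reactants: 4 [4-(benzyloxy)-3-methoxyphenyl]methanol
Product: 6 diethyl [4-(benzyloxy)-3-methoxybenzyl]phosphonate, via benzylic chloride 5 (not isolated)
Conditions: SOCl2, CH2Cl2, 0 °C to rt; evaporate; P(OEt)3 (neat), 130 °C
Reagents that add atoms: triethyl phosphite CCOP(OCC)OCC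
Why: Chlorodehydroxylation of the electron-rich benzylic alcohol followed by a Michaelis–Arbuzov reaction, in which the phosphite is alkylated by the reactive benzylic chloride and the phosphonium ion loses chloroethane; telescoping avoids storing the labile chloride.

Step 4
Reactants: 2 2-bromo-3,5-bis(benzyloxy)benzaldehyde, 6 diethyl [4-(benzyloxy)-3-methoxybenzyl]phosphonate
Product: 7 (E)-2-bromo-3,5-bis(benzyloxy)-4'-benzyloxy-3'-methoxystilbene
Conditions: KOtBu, THF, 0 °C to rt
Reagents that add atoms: none
Why: Horner–Wadsworth–Emmons olefination of a non-enolisable aldehyde; the aryl-stabilised phosphonate carbanion adds reversibly and eliminates through the anti pathway, which should give the (E)-alkene, and the aryl bromide is inert to the alkoxide.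

Step 5
Reactants: 7 (E)-2-bromo-3,5-bis(benzyloxy)-4'-benzyloxy-3'-methoxystilbene
Product: 10 [2,4-bis(benzyloxy)-6-[(E)-2-(4-benzyloxy-3-methoxyphenyl)ethenyl]phenyl]boronic acid, via aryllithium 8 (not isolated), via lithium triisopropoxyborate 9 (not isolated)
Conditions: B(OiPr)3 (1.5 equiv) present from the start, n-BuLi (1.1 equiv) added last, THF/toluene, −78 °C; then 1 M HCl to pH 5, 0 °C
Reagents that add atoms: triisopropyl borate CC(C)OB(OC(C)C)OC(C)C; water O
Why: Lithiation–borylation with in-situ quench; bromine–lithium exchange at −78 °C is faster than attack of butyllithium on the borate, the stilbene or the benzylic C–H bonds, so the aryllithium is trapped as the ate complex as it forms and brief mild acid hydrolysis should release the boronic acid with boron at the future C4a.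

Step 6
Reactants: 11 2-methoxy-4-nitrophenol
Product: 12 1-(benzyloxy)-2-methoxy-4-nitrobenzene
Conditions: BnBr, K2CO3, DMF, 60 °C
Reagents that add atoms: benzyl bromide BrCc1ccccc1
Why: Williamson ether synthesis; the acidic nitrophenol is deprotonated by carbonate and the phenoxide is alkylated by the benzylic bromide in an SN2 reaction.

Step 7
Reactants: 12 1-(benzyloxy)-2-methoxy-4-nitrobenzene
Product: 13 4-(benzyloxy)-3-methoxyaniline
Conditions: Fe powder, NH4Cl, EtOH/H2O, 80 °C
Reagents that add atoms: none
Why: Béchamp-type iron reduction of the nitro group by electron transfer from the metal, which cannot hydrogenolyse the benzyl ether as hydrogenation over palladium on carbon would.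

Step 8
Reactants: 13 4-(benzyloxy)-3-methoxyaniline
Product: 14 4-(benzyloxy)-3-methoxybenzenediazonium tetrafluoroborate
Conditions: t-BuONO, HBF4 (48% aq.), EtOH, 0 °C; precipitation with Et2O
Reagents that add atoms: tert-butyl nitrite CC(C)(C)ON=O; tetrafluoroboric acid [H+].F[B-](F)(F)F
Why: Diazotisation of the primary arylamine by the nitrosonium equivalent formed from the alkyl nitrite in acid; the para-alkoxy group stabilises the diazonium ion, which should precipitate as its storable tetrafluoroborate while the benzyl ether survives the cold acid.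

Step 9
Reactants: 10 [2,4-bis(benzyloxy)-6-[(E)-2-(4-benzyloxy-3-methoxyphenyl)ethenyl]phenyl]boronic acid (limiting), 14 4-(benzyloxy)-3-methoxybenzenediazonium tetrafluoroborate (moderate excess), 15 benzyl acrylate (moderate excess)
Product: 16 benzyl (3R)-3-[2,4-bis(benzyloxy)-6-[(E)-2-(4-benzyloxy-3-methoxyphenyl)ethenyl]phenyl]-3-(4-benzyloxy-3-methoxyphenyl)propanoate
Conditions: Pd2(dba)3 (5 mol %), chiral BINAM-derived phosphoric acid (N,N'-diaryl phosphorodiamidic acid type, 12 mol %, antipode giving R), Na2CO3 (solid), MTBE/toluene, rt, dark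
Reagents that add atoms: none
Why: Zerovalent palladium takes up diazonium salt 14 with loss of N2 to give a cationic guaiacyl–palladium species ion-paired with the chiral phosphate, which inserts acrylate 15 with the aryl group on the β-carbon; β-hydride elimination and reinsertion of the Pd–H into the bound cinnamate with reversed regiochemistry move palladium to the benzylic carbon, where the para-oxygenated guaiacyl ring holds it as a π-benzyl complex, and transmetalation with 10 followed by reductive elimination forges the C4–C4a bond. The closest known reaction type is the palladium-catalysed enantioselective 1,1-diarylation of benzyl acrylates with aryldiazonium salts and arylboronic acids under chiral anion phase transfer, a Heck–Matsuda insertion relayed into a Suzuki-type coupling. No ring is closed in this step; the lactone is formed only in step 10. The new stereocentre C4 is set (R) under catalyst control by the chiral phosphate counter-anion of the cationic palladium intermediates, and the antipodal acid would give (S). The step needs 1,1- over 1,2-(Heck) selectivity, secured by π-benzyl stabilisation from the electron-rich guaiacyl group; acrylate over stilbene chemoselectivity, secured by the much faster insertion of the terminal electron-poor alkene used in excess; and a fixed attachment site on ring A, secured by the boron placed at C4a through the earlier bromination. Slow transmetalation of the di-ortho-substituted boronic acid is the accepted risk.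

Step 10
Reactants: 16 benzyl (3R)-3-[2,4-bis(benzyloxy)-6-[(E)-2-(4-benzyloxy-3-methoxyphenyl)ethenyl]phenyl]-3-(4-benzyloxy-3-methoxyphenyl)propanoate
Product: 18 (4R)-7-hydroxy-4-(4-hydroxy-3-methoxyphenyl)-5-[(E)-2-(4-hydroxy-3-methoxyphenyl)ethenyl]-3,4-dihydro-2H-chromen-2-one (CNP0277187.1), via seco-acid 17 (not isolated)
Conditions: BCl3 (1 M in CH2Cl2, excess), C6HMe5 (excess), CH2Cl2, −78 to −20 °C; H2O quench (no alcohol); then TsOH·H2O (cat.), MeCN, 40 °C
Reagents that add atoms: none
Why: Lewis-acid debenzylation in which BCl3 ionises the five benzyl–oxygen bonds and pentamethylbenzene captures the benzyl cations by Friedel–Crafts alkylation, cold conditions that should spare the aryl methyl ethers and the stilbene (no hydrogenation is involved); the freed C8a phenol then closes the lactone by acid-catalysed 6-exo-trig acyl substitution at C2, only this ortho oxygen being able to reach, C4 is not touched, and any benzyl ester surviving the cold stage would close in the same way with loss of benzyl alcohol.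

Compound list
1 | 3,5-bis(benzyloxy)benzaldehyde | O=Cc1cc(OCc2ccccc2)cc(OCc2ccccc2)c1 | starting material
2 | 2-bromo-3,5-bis(benzyloxy)benzaldehyde | O=Cc1cc(OCc2ccccc2)cc(OCc2ccccc2)c1Br | intermediate
3 | 4-(benzyloxy)-3-methoxybenzaldehyde (O-benzylvanillin) | COc1cc(C=O)ccc1OCc1ccccc1 | starting material
4 | [4-(benzyloxy)-3-methoxyphenyl]methanol | COc1cc(CO)ccc1OCc1ccccc1 | intermediate
5 | 1-(benzyloxy)-4-(chloromethyl)-2-methoxybenzene | COc1cc(CCl)ccc1OCc1ccccc1 | intermediate
6 | diethyl [4-(benzyloxy)-3-methoxybenzyl]phosphonate | CCOP(=O)(OCC)Cc1ccc(OCc2ccccc2)c(OC)c1 | intermediate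
7 | (E)-2-bromo-3,5-bis(benzyloxy)-4'-benzyloxy-3'-methoxystilbene | COc1cc(/C=C/c2cc(OCc3ccccc3)cc(OCc3ccccc3)c2Br)ccc1OCc1ccccc1 | intermediate
8 | [2,4-bis(benzyloxy)-6-[(E)-2-(4-benzyloxy-3-methoxyphenyl)ethenyl]phenyl]lithium | COc1cc(/C=C/c2cc(OCc3ccccc3)cc(OCc3ccccc3)c2[Li])ccc1OCc1ccccc1 | intermediate
9 | lithium [2,4-bis(benzyloxy)-6-[(E)-2-(4-benzyloxy-3-methoxyphenyl)ethenyl]phenyl]tri(propan-2-yloxy)borate | COc1cc(/C=C/c2cc(OCc3ccccc3)cc(OCc3ccccc3)c2[B-](OC(C)C)(OC(C)C)OC(C)C)ccc1OCc1ccccc1.[Li+] | intermediate
10 | [2,4-bis(benzyloxy)-6-[(E)-2-(4-benzyloxy-3-methoxyphenyl)ethenyl]phenyl]boronic acid | COc1cc(/C=C/c2cc(OCc3ccccc3)cc(OCc3ccccc3)c2B(O)O)ccc1OCc1ccccc1 | intermediate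
11 | 2-methoxy-4-nitrophenol | COc1cc([N+](=O)[O-])ccc1O | starting material
12 | 1-(benzyloxy)-2-methoxy-4-nitrobenzene | COc1cc([N+](=O)[O-])ccc1OCc1ccccc1 | intermediate
13 | 4-(benzyloxy)-3-methoxyaniline | COc1cc(N)ccc1OCc1ccccc1 | intermediate
14 | 4-(benzyloxy)-3-methoxybenzenediazonium tetrafluoroborate | COc1cc([N+]#N)ccc1OCc1ccccc1.F[B-](F)(F)F | intermediate
15 | benzyl acrylate | C=CC(=O)OCc1ccccc1 | starting material
16 | benzyl (3R)-3-[2,4-bis(benzyloxy)-6-[(E)-2-(4-benzyloxy-3-methoxyphenyl)ethenyl]phenyl]-3-(4-benzyloxy-3-methoxyphenyl)propanoate | COc1cc(/C=C/c2cc(OCc3ccccc3)cc(OCc3ccccc3)c2[C@@H](c2ccc(OCc3ccccc3)c(OC)c2)CC(=O)OCc2ccccc2)ccc1OCc1ccccc1 | intermediate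
17 | (3R)-3-[2,4-dihydroxy-6-[(E)-2-(4-hydroxy-3-methoxyphenyl)ethenyl]phenyl]-3-(4-hydroxy-3-methoxyphenyl)propanoic acid | COc1cc(/C=C/c2cc(O)cc(O)c2[C@@H](c2ccc(O)c(OC)c2)CC(=O)O)ccc1O | intermediate
18 | (4R)-7-hydroxy-4-(4-hydroxy-3-methoxyphenyl)-5-[(E)-2-(4-hydroxy-3-methoxyphenyl)ethenyl]-3,4-dihydro-2H-chromen-2-one (CNP0277187.1) | COc1cc(/C=C/c2cc(O)cc3c2[C@@H](c2ccc(O)c(OC)c2)CC(=O)O3)ccc1O | target

Total step count: 10.
Longest linear sequence: 6 steps (steps 2, 3, 4, 5, 9 and 10, from compound 3).

Steps most likely to fail

Step 9. Transmetalation of the di-ortho-substituted boronic acid may be too slow. β-Hydride elimination with release of the simple Heck product, direct biaryl coupling or arylation of the stilbene alkene could then take over, and facial selectivity at C4 may be poor. The fallback exchanges the roles of the two aryl groups and uses only known chemistry. It sets out from bromostilbene 7. A Mizoroki–Heck reaction with benzyl acrylate 15 (Pd(OAc)2, P(o-tol)3, Et3N, DMF, 100 °C) should give benzyl (E)-3-[2,4-bis(benzyloxy)-6-[(E)-2-(4-benzyloxy-3-methoxyphenyl)ethenyl]phenyl]prop-2-enoate F1. A rhodium-catalysed asymmetric conjugate addition (Hayashi–Miyaura reaction) of commercial, unhindered (4-benzyloxy-3-methoxyphenyl)boronic acid (COc1cc(B(O)O)ccc1OCc1ccccc1) then adds the guaiacyl group to the β-carbon under ligand control, using [RhCl(C2H4)2]2, a chiral bicyclic diene ligand (antipode chosen for R), KOH (cat.) and dioxane/H2O at 50 °C. The rhodium aryl adds only to the enoate, not to the stilbene. The fallback comes back to the route at compound 16.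

Step 5. The electron-rich, doubly ortho-substituted boronic acid may protodeboronate during work-up, and butyllithium may add to the stilbene or metalate the benzylic position of the ortho benzyl ether. The fallback avoids organolithium chemistry. It sets out from bromostilbene 7. A palladium-catalysed Miyaura borylation (B2pin2, Pd2(dba)3, XPhos, KOAc, dioxane, 100 °C) should give 2-[2,4-bis(benzyloxy)-6-[(E)-2-(4-benzyloxy-3-methoxyphenyl)ethenyl]phenyl]-4,4,5,5-tetramethyl-1,3,2-dioxaborolane F2. Oxidative removal of the pinacol group (NaIO4, NH4OAc, acetone/H2O, rt) then returns to the route at boronic acid 10.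

Step 10. The Lewis acid and the HCl it generates may attack the electron-rich stilbene by hydrochlorination or cationic Friedel–Crafts cyclisation, or a methyl ether may be lost while the benzyl groups are cleaved. The fallback replaces Lewis-acid cleavage by reductive, non-acidic cleavage. It sets out from compound 16. Silane-mediated palladium debenzylation (Pd(OAc)2 (cat.), Et3SiH, Et3N, CH2Cl2, rt), a method known to spare alkenes, should transfer the benzyl groups to toluene and leave triethylsilyl (3R)-3-[2,4-bis(triethylsilyloxy)-6-[(E)-2-(3-methoxy-4-triethylsilyloxyphenyl)ethenyl]phenyl]-3-(3-methoxy-4-triethylsilyloxyphenyl)propanoate F3. Its silyl ester and aryl silyl ethers are then hydrolysed with AcOH/THF/H2O at rt. The fallback comes back to the route at seco-acid 17, which is lactonised with catalytic TsOH as in step 10.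

Further compounds
F1 | step 9 | benzyl (E)-3-[2,4-bis(benzyloxy)-6-[(E)-2-(4-benzyloxy-3-methoxyphenyl)ethenyl]phenyl]prop-2-enoate | COc1cc(/C=C/c2cc(OCc3ccccc3)cc(OCc3ccccc3)c2/C=C/C(=O)OCc2ccccc2)ccc1OCc1ccccc1
F2 | step 5 | 2-[2,4-bis(benzyloxy)-6-[(E)-2-(4-benzyloxy-3-methoxyphenyl)ethenyl]phenyl]-4,4,5,5-tetramethyl-1,3,2-dioxaborolane | COc1cc(/C=C/c2cc(OCc3ccccc3)cc(OCc3ccccc3)c2B2OC(C)(C)C(C)(C)O2)ccc1OCc1ccccc1
F3 | step 10 | triethylsilyl (3R)-3-[2,4-bis(triethylsilyloxy)-6-[(E)-2-(3-methoxy-4-triethylsilyloxyphenyl)ethenyl]phenyl]-3-(3-methoxy-4-triethylsilyloxyphenyl)propanoate | COc1cc(/C=C/c2cc(O[Si](CC)(CC)CC)cc(O[Si](CC)(CC)CC)c2[C@@H](c2ccc(O[Si](CC)(CC)CC)c(OC)c2)CC(=O)O[Si](CC)(CC)CC)ccc1O[Si](CC)(CC)CC
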